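# Proposed total synthesis of artelasticin (18)

## Analysis of the target

Artelasticin (18) is a 2-aryl-4H-chromen-4-one. Ring A is hexasubstituted (hydroxyls at C5 and C7, prenyl groups at C6 and C8), ring C carries a third prenyl group at C3, and ring B is a 2,4-dihydroxyphenyl group. The molecule has no stereocentre, so the problem is one of regiochemistry and functional group tolerance. The sensitive parts are the three trisubstituted alkenes, each next to a free phenol and liable to close to a dimethylchroman under acid, and the electron-rich polyphenol itself. The hard part is the fully substituted ring A: C-prenylation of a phloroglucinol nucleus gives mixtures of O- and C-alkylated and of mono- and bis-alkylated products. In addition, the 2'-hydroxyl of ring B is a second nucleophile that could close a pyranone ring the wrong way round. The strategy rests on the substitution pattern along C8a–C8–C7–C6–C5–C4a–C4–C3–C2: C8a, C7, C5, C4 and C2 carry oxygen, and C8, C6 and C3 carry prenyl groups. Read this way, the nine carbons are a poly-β-carbonyl chain (an ester at C8a, ketones at C7, C5, C4 and C2) whose only unsubstituted methylene is C4a, and a bond from C4a to C8a folds it into ring A. The acylphloroglucinol so formed has a mirror plane through C4a and C7, so ring C can later close on either ortho hydroxyl and give one flavone.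

## Retrosynthetic reasoning

**18 from 17.** The last bonds cut are the two O–H bonds of ring B, traced back to the allyl ethers of 17. The ring B oxygens must stay masked throughout, because the 2'-oxygen would otherwise compete in the closure of ring C and free phenols would not survive the carbanion chemistry. Allyl ethers are preferred to acetal-type groups because 18 has four phenols flanked by prenyl groups, and an acidic unmasking is the operation the target tolerates least. Zerovalent palladium removes allyl ethers under neutral conditions and leaves the prenyl groups, which have no leaving group, alone.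

**17 from 16.** Ring C is opened at the O1–C2 bond and the C2=C3 double bond is traced back to the ring B ketone, which leads to the 1,3-diketone 16. Nothing is gained by cutting elsewhere, since 16 already holds every carbon of 18. The forward reaction is a cyclodehydration. Ring A of 16 is symmetric, so both ortho hydroxyls give 17, and with ring B still allylated no other oxygen can close onto a carbonyl.

**16 from 15.** Ring A is opened at the C4a–C8a bond, which gives the open-chain tetraketo ester 15. Chain numbering runs from the ester carbon: C1 becomes C8a, C2 C8, C3 C7, C4 C6, C5 C5, C6 C4a, C7 C4, C8 C3 and C9 C2. This is the one ring bond whose cleavage pairs the only methylene of the chain (C6) as nucleophile with its only carboxylic ester (C1) as electrophile. Any other cut would ask a prenyl-bearing methine to attack a ketone and would end in a ring that cannot aromatise. The gain is that ring A, its three oxygens and its two prenyl groups all come from an acyclic precursor in which each substituent was placed by alkylation of a defined carbon. The forward reaction must be an intramolecular C-acylation in the presence of four ketones and must win over aldol closures and lactone formation; a chelating magnesium alkoxide base in its parent alcohol is the means.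

**15 from 13 and 8, by way of 14.** The chain is cut at C6–C7. This gives two β-dicarbonyl pieces of similar size and makes the nucleophile the unhindered terminal methyl carbon of 13. Cuts at C4–C5 or C8–C9 would need secondary carbanions or acyl donors lying between two further carbonyl groups. The ring B keto ester 7 itself is not a workable partner: the hydrogen between its carbonyls is far more acidic than the conjugate acid of the terminal carbanion of 13 and would quench it, and as a preformed enolate 7 is a feeble, hindered acyl donor. That carbon is therefore made sp2 and hydrogen-free in the silyl enol ether 8, whose ester is then the only electrophilic site. Acylation gives 14. The C9 ketone of 15 is then freed by fluoride at silicon and not by acid, because neutral 14, a β-silyloxy enone, would close onto its C5 enol to a 4-pyranone if acidified first.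

**8 from 1.** 8 is traced back through O-silylation to 7, through the C8–CH2 bond to 5 and prenyl bromide 6, through the C7–C8 bond to the acetophenone 3 and 4, and through the two O–allyl bonds to 1 and 2. Each cut is at a position only one reagent can reach: 3 has a single enolisable carbon and 5 a single doubly activated carbon. The C8 prenyl group, the future C3 substituent of ring C, is thus fixed without ambiguity.

**13 from 9.** 13 is cut at C4–C5 to the keto ester 11 and the acetyl donor 12, and 11 is cut at its two C–CH2 bonds to methyl acetoacetate 9 and two equivalents of 6. The order follows acidity: the γ-carbon of 9 is alkylated first through the dianion (10), the α-carbon second under weak base (11), and the acetyl group comes last. Once the acetyl group is present, the methine between the two ketones of 13 would be the preferred site of further alkylation and would take a second prenyl group. In this way the future C8 and C6 substituents of ring A each go to one carbon only.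

## Alternatives that were turned down

**Alternative 1:** The C2=C3 double bond of ring C is cut. This leads back to the aryl ester A1, a ring B benzoate of a ring A phenol whose ortho acyl group is a prenyl-substituted triphenylphosphonium ylide. On heating, the ylide carbon (future C3) would attack the ester carbonyl (future C2) in an intramolecular Wittig reaction and give the fully protected flavone A2.
- For: ring C closes under neutral conditions, the C3 prenyl group is fixed on the ylide carbon beforehand, and no hemiketal has to be dehydrated. On the predictability of the ring-forming event itself this plan is stronger than a polyketide folding.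
- Against: A1 presupposes a finished ring A, a hexasubstituted ketone with two C-prenyl groups and three oxygens that must be told apart. The only direct access is the unselective C-prenylation of an acylphloroglucinol. The ylide is stabilised and α-branched and the ester is flanked by ortho substituents on both sides, so forcing conditions would be needed. Four acetals would then have to be removed with acid beside three prenyl groups.
- Comparison: the chosen strategy gives up the well-behaved olefination. In its place it offers a ring A whose prenyl groups are set by enolate alkylations before the ring exists, no differentiation of the ring A oxygens, and fewer steps.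

**Alternative 2:** Ring A is taken apart at C5–C6, C7–C8 and C4a–C5. This leads to the pyranonyl diazoketone A3, which already carries ring B, the C3 prenyl group and a prenyl-substituted diazoacetyl side chain, and to the prenylated siloxyalkyne A4. Irradiation would trigger Wolff rearrangement of A3 to a vinylketene, [2+2] addition of A4, four-electron ring opening and six-electron electrocyclisation (Danheiser benzannulation). The product is the flavone A5 with a free 5-hydroxyl and a silylated 7-hydroxyl.
- For: the benzannulation is regiospecific and convergent, places both ring A prenyl groups and both oxygens in one step, and delivers the two oxygens differentiated. In regiochemical certainty of the ring-forming step it is at least the equal of the chosen plan.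
- Against: the target needs no such differentiation. A3 has an alkyl group with β-hydrogens on the diazo carbon, so 1,2-hydrogen shift to an enone competes with the Wolff rearrangement. The ketene intermediates arise next to three prenyl alkenes, themselves partners for ketene [2+2] addition. The pyranone chromophore absorbs where the diazoketone does, and A3 and A4 each need a long preparation.
- Comparison: the chosen route is much shorter and uses only enolate chemistry on bulk starting materials. In place of the regiospecific pericyclic cascade it offers a folding whose selectivity is enforced by the substitution pattern of the chain.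

**Alternative 3:** The two C–CH2 bonds at C6 and C8 are cut. This leads to the flavone A6, in which both ring A oxygens carry 1,1-dimethylallyl groups and C6 and C8 are unsubstituted. Heating would induce two aromatic Claisen rearrangements, each turning a tertiary allyl ether into a C-prenyl group, and give A7.
- For: the flavone core is made by standard chemistry, the rearrangement is neutral and inverts the allyl unit so that normal prenyl groups result, and two C–C bonds form in one operation. As a late-stage way to put prenyl groups on an existing ring A it is more direct than anything in the chosen route.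
- Against: a tertiary allyl ether must be built on the chelated, hindered 5-hydroxyl, which usually takes a propargylation and a partial reduction per ether. The 7-ether can migrate to C6 as well as C8, while the 5-ether can only go to C6. If C6 is taken first, the second group reaches C8 by a para shift and arrives as the reverse-prenyl isomer. The C3 prenyl group must still be built in beforehand, and A7 needs acidic unmasking of ring B.
- Comparison: the chosen strategy avoids every regiochemical question on ring A, because each prenyl group is attached to an acyclic carbon that has only one place to go in the ring.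

Key step: step 9

Remark on the chemistry: 7, 11, 13, 15 and 16 have epimerisable stereocentres between carbonyl groups and are handled as mixtures of stereoisomers and keto–enol tautomers, and 8 and 14 as E/Z mixtures. All these elements disappear by step 10, so the SMILES carry no configuration.

## Route

Step 1
Reactants: 1 2,4-dihydroxyacetophenone; 2 allyl bromide
Product: 3 1-[2,4-bis(prop-2-en-1-yloxy)phenyl]ethanone
Conditions: 2 (2.5 equiv), K2CO3 (3 equiv), DMF, 60 °C
Reagents that add atoms: none
Why: Twofold Williamson etherification; the chelated 2-hydroxyl is slower but is alkylated in DMF with excess 2. Allyl ethers resist the strong bases and the methoxide used later and can be removed at the end without acid.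

Step 2
Reactants: 3 1-[2,4-bis(prop-2-en-1-yloxy)phenyl]ethanone; 4 dimethyl carbonate
Product: 5 methyl 3-[2,4-bis(prop-2-en-1-yloxy)phenyl]-3-oxopropanoate
Conditions: NaH (2.5 equiv), 4 (5 equiv), THF, reflux; aq. HCl work-up
Reagents that add atoms: none
Why: Crossed Claisen condensation (C-methoxycarbonylation) of the ketone enolate with dimethyl carbonate, driven to completion by deprotonation of the β-keto ester formed. The ketone has a single enolisable position, so no regiochemical question arises.

Step 3
Reactants: 5 methyl 3-[2,4-bis(prop-2-en-1-yloxy)phenyl]-3-oxopropanoate; 6 prenyl bromide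
Product: 7 methyl 2-[2,4-bis(prop-2-en-1-yloxy)benzoyl]-5-methylhex-4-enoate
Conditions: 6 (1.05 equiv), K2CO3 (1.5 equiv), acetone, reflux
Reagents that add atoms: none
Why: C-alkylation (SN2) of the stabilised β-keto ester enolate by the reactive allylic bromide; weak base and one equivalent of 6 limit dialkylation. The new stereocentre is racemic and is erased in step 4.

Step 4
Reactants: 7 methyl 2-[2,4-bis(prop-2-en-1-yloxy)benzoyl]-5-methylhex-4-enoate
Product: 8 methyl 3-[2,4-bis(prop-2-en-1-yloxy)phenyl]-2-(3-methylbut-2-en-1-yl)-3-[tri(propan-2-yl)silyloxy]prop-2-enoate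
Conditions: iPr3SiOTf (1.3 equiv), Et3N (2.5 equiv), CH2Cl2, 0 → 25 °C; aq. NaHCO3 work-up
Reagents that add atoms: triisopropylsilyl trifluoromethanesulfonate, CC(C)[Si](OS(=O)(=O)C(F)(F)F)(C(C)C)C(C)C
Why: Soft enolisation and O-silylation of the β-keto ester gives the β-silyloxy acrylate, so the carbon between the carbonyls loses its acidic hydrogen and the ester can later serve as a non-enolisable acyl donor. The bulky silyl group resists attack by carbanions and lithium methoxide, and the E/Z ratio is irrelevant.

Step 5
Reactants: 9 methyl acetoacetate; 6 prenyl bromide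
Product: 10 methyl 7-methyl-3-oxooct-6-enoate
Conditions: NaH (1.1 equiv), THF, 0 °C; n-BuLi (1.05 equiv), 0 °C; 6 (1.0 equiv), 0 → 25 °C; aq. HCl work-up
Reagents that add atoms: none
Why: γ-Alkylation of the dianion of a β-keto ester: the second, more basic carbanion at the terminal methyl group reacts selectively with the allylic bromide.

Step 6
Reactants: 10 methyl 7-methyl-3-oxooct-6-enoate; 6 prenyl bromide
Product: 11 methyl 7-methyl-2-(3-methylbut-2-en-1-yl)-3-oxooct-6-enoate
Conditions: 6 (1.05 equiv), K2CO3 (1.5 equiv), acetone, reflux
Reagents that add atoms: none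
Why: α-Alkylation (SN2) of the β-keto ester monoanion at C2, done after the γ-alkylation so that each prenyl group enters at one defined carbon. The stereocentre is racemic and epimerisable.

Step 7
Reactants: 11 methyl 7-methyl-2-(3-methylbut-2-en-1-yl)-3-oxooct-6-enoate; 12 N-methoxy-N-methylacetamide
Product: 13 methyl 2,4-bis(3-methylbut-2-en-1-yl)-3,5-dioxohexanoate
Conditions: LiN(iPr)2 (2.2 equiv), THF, −78 → 0 °C; 12 (1.1 equiv), −78 → 0 °C; cold 1 M HCl
Reagents that add atoms: none
Why: Acylation of the γ-carbanion of the β-keto ester dianion with a Weinreb amide; the chelated tetrahedral adduct survives until work-up, so the more acidic product cannot quench unreacted dianion and no second addition occurs. The acetyl group is introduced last because the methine between the two ketones of 13 would otherwise be the preferred site of any later alkylation.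

Step 8
Reactants: 13 methyl 2,4-bis(3-methylbut-2-en-1-yl)-3,5-dioxohexanoate; 8 methyl 3-[2,4-bis(prop-2-en-1-yloxy)phenyl]-2-(3-methylbut-2-en-1-yl)-3-[tri(propan-2-yl)silyloxy]prop-2-enoate
Product: 15 methyl 9-[2,4-bis(prop-2-en-1-yloxy)phenyl]-2,4,8-tris(3-methylbut-2-en-1-yl)-3,5,7,9-tetraoxononanoate, via silyl enol ether 14 (not isolated)
Conditions: 13 (2 equiv), LiN(iPr)2 (6.2 equiv), THF, −78 → 0 °C; 8 (1 equiv), −78 → 0 °C; AcOH, −78 °C; Bu4NF, THF, 0 °C
Reagents that add atoms: none
Why: Claisen-type acylation of the terminal carbanion of the trilithio derivative of 13 (C4, C2 and the methyl group deprotonated) by the non-enolisable ester 8, the classical way of lengthening a poly-β-carbonyl chain; the β-carbon of 8 is fully substituted and electron-rich, so attack should go to the ester carbonyl, and the second equivalent of trianion takes up the proton of the more acidic product. Fluoride under acetate buffering then cleaves the silyl enol ether at silicon and frees the C9 ketone without the acid that would close 14 to a 4-pyranone; 15 is used crude.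

Step 9
Reactants: 15 methyl 9-[2,4-bis(prop-2-en-1-yloxy)phenyl]-2,4,8-tris(3-methylbut-2-en-1-yl)-3,5,7,9-tetraoxononanoate
Product: 16 1-[2,4-bis(prop-2-en-1-yloxy)phenyl]-2-(3-methylbut-2-en-1-yl)-3-[2,4,6-trihydroxy-3,5-bis(3-methylbut-2-en-1-yl)phenyl]propane-1,3-dione
Conditions: Mg(OMe)2 (6 equiv), MeOH, 25 → 50 °C; cold 1 M HCl
Reagents that add atoms: none
Why: Mg(OMe)2 turns 15 into a chelated magnesium polyenolate; the enolate carbon C6, the only methylene of the chain, attacks the ester carbon C1, methoxide leaves, and the cyclohexane-1,3,5-trione tautomerises to the aromatic triphenol. The closest known reaction type is the magnesium methoxide Claisen cyclisation of 3,5,7-triketo esters to acylphloroglucinols. Ring A closes in a Dieckmann-type 6-exo-trig mode, which is allowed whether the enolate double bond lies inside or outside the forming ring. No stereocentre is created: C2 and C4 become aromatic carbons and C8 remains an enolisable methine that is lost in step 10. The step needs C-acylation at C6 in preference to aldol closure and to O-acylation. Each aldol mode (C2 onto C7, C4 onto C9, C8 onto C3) uses a tertiary, prenyl-bearing carbanion against a hindered ketone and gives a ring with a quaternary carbon that can never aromatise, so these adducts have no aromatic sink and should stay in retro-aldol equilibrium. Lactonisation through the C5 enolate oxygen is reversible under methoxide, whereas the Claisen product leaves the equilibrium as a stable magnesium tris-phenoxide. Allyl ethers and prenyl groups are inert to the base, and any 17 formed during the acidic work-up converges in the next step.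

Step 10
Reactants: 16 1-[2,4-bis(prop-2-en-1-yloxy)phenyl]-2-(3-methylbut-2-en-1-yl)-3-[2,4,6-trihydroxy-3,5-bis(3-methylbut-2-en-1-yl)phenyl]propane-1,3-dione
Product: 17 2-[2,4-bis(prop-2-en-1-yloxy)phenyl]-5,7-dihydroxy-3,6,8-tris(3-methylbut-2-en-1-yl)-4H-chromen-4-one
Conditions: p-TsOH·H2O (0.1 equiv), MeOH, 25 °C
Reagents that add atoms: none
Why: An ortho hydroxyl of ring A adds to the ring B ketone to give a cyclic hemiketal, which is dehydrated under mild acid catalysis to the 4-pyranone (cyclodehydration of a 2-hydroxyaryl 1,3-diketone). The two ortho hydroxyls are equivalent and the ring B oxygens are still protected, so one flavone should result, and catalytic acid at room temperature is too weak to cyclise the prenyl groups onto the phenols.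

Step 11
Reactants: 17 2-[2,4-bis(prop-2-en-1-yloxy)phenyl]-5,7-dihydroxy-3,6,8-tris(3-methylbut-2-en-1-yl)-4H-chromen-4-one
Product: 18 artelasticin
Conditions: Pd(PPh3)4 (5 mol%), morpholine (6 equiv), THF, 25 °C
Reagents that add atoms: none
Why: Zerovalent palladium ionises the aryl allyl ethers to π-allyl complexes and phenoxides (Tsuji–Trost-type deallylation), and morpholine captures the allyl groups irreversibly. The prenyl groups have no leaving group and stay untouched, and no acid is present that could cyclise them onto the four free phenols.

## Compound list

1 | 1-(2,4-dihydroxyphenyl)ethanone (2,4-dihydroxyacetophenone) | CC(=O)c1ccc(O)cc1O | starting material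
2 | 3-bromoprop-1-ene (allyl bromide) | C=CCBr | starting material
3 | 1-[2,4-bis(prop-2-en-1-yloxy)phenyl]ethanone | CC(=O)c1ccc(OCC=C)cc1OCC=C | intermediate
4 | dimethyl carbonate | COC(=O)OC | starting material
5 | methyl 3-[2,4-bis(prop-2-en-1-yloxy)phenyl]-3-oxopropanoate | COC(=O)CC(=O)c1ccc(OCC=C)cc1OCC=C | intermediate
6 | 1-bromo-3-methylbut-2-ene (prenyl bromide) | CC(C)=CCBr | starting material
7 | methyl 2-[2,4-bis(prop-2-en-1-yloxy)benzoyl]-5-methylhex-4-enoate (racemic) | COC(=O)C(CC=C(C)C)C(=O)c1ccc(OCC=C)cc1OCC=C | intermediate
8 | methyl 3-[2,4-bis(prop-2-en-1-yloxy)phenyl]-2-(3-methylbut-2-en-1-yl)-3-[tri(propan-2-yl)silyloxy]prop-2-enoate (E/Z mixture) | COC(=O)C(CC=C(C)C)=C(O[Si](C(C)C)(C(C)C)C(C)C)c1ccc(OCC=C)cc1OCC=C | intermediate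
9 | methyl 3-oxobutanoate (methyl acetoacetate) | COC(=O)CC(C)=O | starting material
10 | methyl 7-methyl-3-oxooct-6-enoate | COC(=O)CC(=O)CCC=C(C)C | intermediate
11 | methyl 7-methyl-2-(3-methylbut-2-en-1-yl)-3-oxooct-6-enoate (racemic) | COC(=O)C(CC=C(C)C)C(=O)CCC=C(C)C | intermediate
12 | N-methoxy-N-methylacetamide | CC(=O)N(C)OC | starting material
13 | methyl 2,4-bis(3-methylbut-2-en-1-yl)-3,5-dioxohexanoate (mixture of stereoisomers and tautomers) | COC(=O)C(CC=C(C)C)C(=O)C(CC=C(C)C)C(C)=O | intermediate
14 | methyl 9-[2,4-bis(prop-2-en-1-yloxy)phenyl]-2,4,8-tris(3-methylbut-2-en-1-yl)-3,5,7-trioxo-9-[tri(propan-2-yl)silyloxy]non-8-enoate (formed in the flask, E/Z mixture) | COC(=O)C(CC=C(C)C)C(=O)C(CC=C(C)C)C(=O)CC(=O)C(CC=C(C)C)=C(O[Si](C(C)C)(C(C)C)C(C)C)c1ccc(OCC=C)cc1OCC=C | intermediate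
15 | methyl 9-[2,4-bis(prop-2-en-1-yloxy)phenyl]-2,4,8-tris(3-methylbut-2-en-1-yl)-3,5,7,9-tetraoxononanoate (mixture of stereoisomers and tautomers) | COC(=O)C(CC=C(C)C)C(=O)C(CC=C(C)C)C(=O)CC(=O)C(CC=C(C)C)C(=O)c1ccc(OCC=C)cc1OCC=C | intermediate
16 | 1-[2,4-bis(prop-2-en-1-yloxy)phenyl]-2-(3-methylbut-2-en-1-yl)-3-[2,4,6-trihydroxy-3,5-bis(3-methylbut-2-en-1-yl)phenyl]propane-1,3-dione (racemic, enolisable) | CC(C)=CCc1c(O)c(CC=C(C)C)c(O)c(C(=O)C(CC=C(C)C)C(=O)c2ccc(OCC=C)cc2OCC=C)c1O | intermediate
17 | 2-[2,4-bis(prop-2-en-1-yloxy)phenyl]-5,7-dihydroxy-3,6,8-tris(3-methylbut-2-en-1-yl)-4H-chromen-4-one | CC(C)=CCc1c(O)c(CC=C(C)C)c2oc(-c3ccc(OCC=C)cc3OCC=C)c(CC=C(C)C)c(=O)c2c1O | intermediate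
18 | artelasticin, 2-(2,4-dihydroxyphenyl)-5,7-dihydroxy-3,6,8-tris(3-methylbut-2-en-1-yl)-4H-chromen-4-one | CC(C)=CCc1c(O)c(CC=C(C)C)c2oc(-c3ccc(O)cc3O)c(CC=C(C)C)c(=O)c2c1O | target

## Step count and least certain steps

Total step count: 11. Longest linear sequence: 8 steps (1, 2, 3, 4, 8, 9, 10, 11) from 1; the branch from 9 (steps 5 to 7) joins at step 8.

**Step 9 (key step).** The most likely failure is diversion of the chain into O-cyclisation: lactone formation through the C5 enolate oxygen, or 4-pyranone formation during the acidic work-up. A second risk is methoxide-induced retro-Claisen cleavage at the 2-substituted diketone units before the hindered, α-branched ester is attacked. Both are favoured by the length of the chain and the extra aryl diketone.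

Fallback (from 13, returning at 16): ring A is closed on a shorter chain before ring B is attached.
- The trianion of 13 is acylated with methyl 5-methylhex-4-enoate to the triketo ester methyl 11-methyl-2,4-bis(3-methylbut-2-en-1-yl)-3,5,7-trioxododec-10-enoate F1.
- Mg(OMe)2 cyclisation of F1, a plain 3,5,7-triketo ester, should give the acylphloroglucinol 5-methyl-1-[2,4,6-trihydroxy-3,5-bis(3-methylbut-2-en-1-yl)phenyl]hex-4-en-1-one F2.
- The ring B acyl group is made from commercial 2,4-dihydroxybenzoic acid: 2 and K2CO3 give prop-2-en-1-yl 2,4-bis(prop-2-en-1-yloxy)benzoate F3, LiOH gives 2,4-bis(prop-2-en-1-yloxy)benzoic acid F4, and oxalyl chloride gives 2,4-bis(prop-2-en-1-yloxy)benzoyl chloride F5.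
- F2 is converted with LiN(SiMe3)2 (about five equivalents) into its polyanion and the ketone enolate is C-aroylated with F5. Any O-aroylated phenoxide rearranges under the same base by Baker–Venkataraman acyl migration, and the product is 16.

**Step 8.** The most likely failure is stalling of the acylation, because proton transfer or silyl transfer outruns addition to a hindered, electron-rich ester carbonyl. Premature desilylation of 8 by the lithium methoxide set free would turn it into an unreactive enolate. Cyclisation of 15 during isolation is a further risk and is the reason for using it crude.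

Fallback (from 8, returning at 15): the acylation is replaced by an aldol addition to a much more electrophilic aldehyde, followed by oxidation.
- 8 is reduced with i-Bu2AlH to the allylic alcohol 3-[2,4-bis(prop-2-en-1-yloxy)phenyl]-2-(3-methylbut-2-en-1-yl)-3-[tri(propan-2-yl)silyloxy]prop-2-en-1-ol F6.
- MnO2 oxidises F6 to the enal 3-[2,4-bis(prop-2-en-1-yloxy)phenyl]-2-(3-methylbut-2-en-1-yl)-3-[tri(propan-2-yl)silyloxy]prop-2-enal F7.
- The trianion of 13 adds to F7 at −78 °C to give the aldol methyl 9-[2,4-bis(prop-2-en-1-yloxy)phenyl]-7-hydroxy-2,4,8-tris(3-methylbut-2-en-1-yl)-3,5-dioxo-9-[tri(propan-2-yl)silyloxy]non-8-enoate F8.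
- Dess–Martin periodinane oxidises the allylic alcohol of F8 to 14, which is desilylated with Bu4NF and AcOH as in step 8 to 15.

**Step 7.** The most likely failure is enolisation of the Weinreb amide by the strongly basic, secondary γ-carbanion in place of addition, together with incomplete formation of the dianion of an α-substituted keto ester.

Fallback (from 11, returning at 13): the dianion of 11 is added to acetaldehyde, which is attacked faster than it is deprotonated, to give methyl 5-hydroxy-2,4-bis(3-methylbut-2-en-1-yl)-3-oxohexanoate F9. The secondary alcohol is then oxidised with Dess–Martin periodinane to 13.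

**Step 11.** The most likely failure is return of the allyl group from the π-allyl complex to the phenoxides, including C-allylation of the electron-rich ring B, if trapping by the amine is slow.

Fallback (from 17, returning at 18): the allyl ethers are isomerised and then hydrolysed, without any π-allyl intermediate. [Ir(cod)(PMePh2)2]PF6, activated with H2, isomerises 17 to the bis-enol ether 5,7-dihydroxy-3,6,8-tris(3-methylbut-2-en-1-yl)-2-[2,4-bis(prop-1-en-1-yloxy)phenyl]-4H-chromen-4-one F10; the trisubstituted prenyl alkenes do not migrate. The enol ethers are then hydrolysed with 0.1 M HCl in acetone–water at 25 °C, far milder than any acetal cleavage, to 18.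

## Further compounds

F1 | step 9 | methyl 11-methyl-2,4-bis(3-methylbut-2-en-1-yl)-3,5,7-trioxododec-10-enoate | COC(=O)C(CC=C(C)C)C(=O)C(CC=C(C)C)C(=O)CC(=O)CCC=C(C)C
F2 | step 9 | 5-methyl-1-[2,4,6-trihydroxy-3,5-bis(3-methylbut-2-en-1-yl)phenyl]hex-4-en-1-one | CC(C)=CCCC(=O)c1c(O)c(CC=C(C)C)c(O)c(CC=C(C)C)c1O
F3 | step 9 | prop-2-en-1-yl 2,4-bis(prop-2-en-1-yloxy)benzoate | C=CCOC(=O)c1ccc(OCC=C)cc1OCC=C
F4 | step 9 | 2,4-bis(prop-2-en-1-yloxy)benzoic acid | OC(=O)c1ccc(OCC=C)cc1OCC=C
F5 | step 9 | 2,4-bis(prop-2-en-1-yloxy)benzoyl chloride | ClC(=O)c1ccc(OCC=C)cc1OCC=C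
F6 | step 8 | 3-[2,4-bis(prop-2-en-1-yloxy)phenyl]-2-(3-methylbut-2-en-1-yl)-3-[tri(propan-2-yl)silyloxy]prop-2-en-1-ol | OCC(CC=C(C)C)=C(O[Si](C(C)C)(C(C)C)C(C)C)c1ccc(OCC=C)cc1OCC=C
F7 | step 8 | 3-[2,4-bis(prop-2-en-1-yloxy)phenyl]-2-(3-methylbut-2-en-1-yl)-3-[tri(propan-2-yl)silyloxy]prop-2-enal | O=CC(CC=C(C)C)=C(O[Si](C(C)C)(C(C)C)C(C)C)c1ccc(OCC=C)cc1OCC=C
F8 | step 8 | methyl 9-[2,4-bis(prop-2-en-1-yloxy)phenyl]-7-hydroxy-2,4,8-tris(3-methylbut-2-en-1-yl)-3,5-dioxo-9-[tri(propan-2-yl)silyloxy]non-8-enoate | COC(=O)C(CC=C(C)C)C(=O)C(CC=C(C)C)C(=O)CC(O)C(CC=C(C)C)=C(O[Si](C(C)C)(C(C)C)C(C)C)c1ccc(OCC=C)cc1OCC=C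
F9 | step 7 | methyl 5-hydroxy-2,4-bis(3-methylbut-2-en-1-yl)-3-oxohexanoate | COC(=O)C(CC=C(C)C)C(=O)C(CC=C(C)C)C(C)O
F10 | step 11 | 5,7-dihydroxy-3,6,8-tris(3-methylbut-2-en-1-yl)-2-[2,4-bis(prop-1-en-1-yloxy)phenyl]-4H-chromen-4-one | CC=COc1ccc(-c2oc3c(CC=C(C)C)c(O)c(CC=C(C)C)c(O)c3c(=O)c2CC=C(C)C)c(OC=CC)c1
A1 | alternative 1 | 3,5-bis(methoxymethoxy)-4,6-bis(3-methylbut-2-en-1-yl)-2-[5-methyl-2-(triphenyl-λ5-phosphanylidene)hex-4-enoyl]phenyl 2,4-bis(methoxymethoxy)benzoate | CC(C)=CCC(=P(c1ccccc1)(c1ccccc1)c1ccccc1)C(=O)c1c(OCOC)c(CC=C(C)C)c(OCOC)c(CC=C(C)C)c1OC(=O)c1ccc(OCOC)cc1OCOC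
A2 | alternative 1 | 2-[2,4-bis(methoxymethoxy)phenyl]-5,7-bis(methoxymethoxy)-3,6,8-tris(3-methylbut-2-en-1-yl)-4H-chromen-4-one | CC(C)=CCc1c(OCOC)c(CC=C(C)C)c2oc(-c3ccc(OCOC)cc3OCOC)c(CC=C(C)C)c(=O)c2c1OCOC
A3 | alternative 2 | 2-[2,4-bis(methoxymethoxy)phenyl]-6-(2-diazo-5-methylhex-4-enoyl)-3-(3-methylbut-2-en-1-yl)-4H-pyran-4-one | CC(C)=CCC(=[N+]=[N-])C(=O)c1cc(=O)c(CC=C(C)C)c(-c2ccc(OCOC)cc2OCOC)o1
A4 | alternative 2 | [(5-methylhex-4-en-1-yn-1-yl)oxy]tri(propan-2-yl)silane | CC(C)=CCC#CO[Si](C(C)C)(C(C)C)C(C)C
A5 | alternative 2 | 2-[2,4-bis(methoxymethoxy)phenyl]-5-hydroxy-3,6,8-tris(3-methylbut-2-en-1-yl)-7-[tri(propan-2-yl)silyloxy]-4H-chromen-4-one | CC(C)=CCc1c(O[Si](C(C)C)(C(C)C)C(C)C)c(CC=C(C)C)c2oc(-c3ccc(OCOC)cc3OCOC)c(CC=C(C)C)c(=O)c2c1O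
A6 | alternative 3 | 2-[2,4-bis(methoxymethoxy)phenyl]-5,7-bis[(2-methylbut-3-en-2-yl)oxy]-3-(3-methylbut-2-en-1-yl)-4H-chromen-4-one | C=CC(C)(C)Oc1cc(OC(C)(C)C=C)c2c(=O)c(CC=C(C)C)c(-c3ccc(OCOC)cc3OCOC)oc2c1
A7 | alternative 3 | 2-[2,4-bis(methoxymethoxy)phenyl]-5,7-dihydroxy-3,6,8-tris(3-methylbut-2-en-1-yl)-4H-chromen-4-one | CC(C)=CCc1c(O)c(CC=C(C)C)c2oc(-c3ccc(OCOC)cc3OCOC)c(CC=C(C)C)c(=O)c2c1O
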